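**Retrosynthetic overview**
1. The target is a C2-symmetric oxolane (O1, C2–C5; 2,3-cis, 3,4-trans, 4,5-cis). Its segment O1–C5(aryl)–C4(carbonyl), with aryl cis to carbonyl, plus C3 and C2, is a γ-lactone skeleton once C2 is written as a carbonyl carbon. The plan rests on this feature.
2. Both aroyl groups are traced back, in two directions at once, to the 3,4-dicarbaldehyde and 2,4-bis(benzyloxy)phenyllithium. The dialdehyde is traced back to an oxolane with CH2OH at C3 and CO2t-Bu at C4.
3. The C2–aryl bond is cut to an arylzinc reagent and the C2–H oxocarbenium ion of the lactol. Hydride goes on first and aryl second, because the incoming group enters anti to the C4 and C5 substituents. The C3–CH2OH bond is cut to the lactone enolate and formaldehyde.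
4. The cis lactone is cut at C4–C5 and O1–C2 into tert-butyl (E)-4-oxobut-2-enoate and 4-(benzyloxy)benzaldehyde (carbene-catalysed homoenolate [3+2] annulation).
5. Ring order: the oxolane is the only ring made. It is closed as the lactone in step 3 and is not opened again.

Key step: step 3

Assumption: the locants O1, C2–C5 in the text are those of the target ring (C5 and C4 come from the annulation), whatever the systematic name of an intermediate says.
Assumption: the sense of induction of the aminoindanol triazolium salt in step 3 cannot be predicted with certainty. Both antipodes of the salt are equally available, and the one that furnishes 6 is used.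

**Step 1**
Reactants: 1 2,2-dimethoxyacetaldehyde (aqueous solution); 2 tert-butyl (triphenylphosphoranylidene)acetate
Product: 3 tert-butyl (E)-4,4-dimethoxybut-2-enoate
Conditions: CH2Cl2, 0 °C → rt
Reagents that add atoms: none
Why: Wittig olefination with an ester-stabilised ylide tolerates the aqueous aldehyde and gives the (E)-enoate, while the acetal masks the second formyl group of the glyoxal unit so that double olefination cannot occur.

**Step 2**
Reactants: 3 tert-butyl (E)-4,4-dimethoxybut-2-enoate
Product: 4 tert-butyl (E)-4-oxobut-2-enoate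
Conditions: aq HCl (1 M, cat.), acetone, rt
Reagents that add atoms: water, O
Why: Acid-catalysed acetal hydrolysis in dilute aqueous acid at room temperature is too mild to ionise the tert-butyl ester, and the (E)-enal is the stable geometry.

**Step 3**
Reactants: 4 tert-butyl (E)-4-oxobut-2-enoate; 5 4-(benzyloxy)benzaldehyde
Product: 6 tert-butyl (2S,3R)-2-[4-(benzyloxy)phenyl]-5-oxooxolane-3-carboxylate (cis lactone)
Conditions: 5 (3 equiv), cis-2-mesityl-5a,10b-dihydro-4H,6H-indeno[2,1-b][1,2,4]triazolo[4,3-d][1,4]oxazin-2-ium chloride (10 mol %, the enantiomer that delivers the (2S,3R)-lactone), DBU (10 mol %), 4 Å MS, toluene, rt; 4 added over 8 h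
Reagents that add atoms: none
Why: Proposed new method: the carbene adds to the formyl group of 4 and proton transfer gives an extended Breslow intermediate whose β-carbon (C4) is also the α-carbon of the tert-butyl ester and so carries most of the nucleophilic character, so that C4 rather than the acyl-anion carbon attacks the formyl carbon of 5 (C5) and forms C4–C5. The resulting enol azolium tautomerises to the acyl azolium, and the C5 alkoxide then attacks the acyl carbon C2 in a 5-exo-trig acyl substitution that forms O1–C2, closes the lactone ring and releases the carbene. The closest known reaction type is the carbene-catalysed homoenolate [3+2] annulation of β-aryl enals with aromatic aldehydes to cis-γ-butyrolactones; what has not been shown is an enal with an acceptor on the β-carbon acting as homoenolate partner of a plain, electron-rich benzaldehyde in enantioselective form. C4 should be set by the face of the dienol left open by the indane wall of the aminoindanol backbone and the orthogonal N-mesityl ring, and C5 by a compact arrangement in which the enol O–H is hydrogen-bonded to the aldehyde oxygen, which places aryl and ester on the same side of the new ring (cis). The step needs C–C bond formation at the β-carbon to win over β-protonation (enolate and redox-ester pathways), over benzoin or Stetter chemistry and over self-annulation of 4: catalytic DBU without protic additives leaves only the weak acid protonated DBU in solution, the N-mesityl triazolium engages enals in preference to benzaldehydes, the ester directs charge to C4, and slow addition of 4 to excess 5 keeps the more electrophilic formyl group of 4 scarce.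

**Step 4**
Reactants: 6 cis lactone
Product: 8 tert-butyl (2S,3R,4S)-2-[4-(benzyloxy)phenyl]-4-(hydroxymethyl)-5-oxooxolane-3-carboxylate, via lithium lactone enolate 7 (not isolated)
Conditions: LiN(SiMe3)2 (1.05 equiv), THF, −78 °C; CH2O (gas, from cracked paraformaldehyde), −78 → −40 °C; AcOH
Reagents that add atoms: formaldehyde, C=O
Why: This is kinetic enolate formation followed by aldol addition to monomeric formaldehyde (α-hydroxymethylation of a lactone, with α-alkylation of paraconic esters as precedent): the lactone α-CH2 (C3) is more acidic and more accessible than the tertiary C4–H next to the bulky ester, formaldehyde approaches the face opposite the C4 ester and C5 aryl group so that C3 is set trans to C4, and low temperature with an acidic quench should forestall proton transfer to C4 and Stobbe-type ring opening.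

**Step 5**
Reactants: 8 hydroxymethyl lactone
Product: 9 tert-butyl (2S,3R,4S)-2-[4-(benzyloxy)phenyl]-4-({[tert-butyl(dimethyl)silyl]oxy}methyl)-5-oxooxolane-3-carboxylate
Conditions: TBSCl, imidazole, CH2Cl2, 0 °C → rt
Reagents that add atoms: tert-butyldimethylsilyl chloride, CC(C)(C)[Si](C)(C)Cl
Why: Standard silylation of a primary alcohol with imidazole leaves the lactone, the ester and the three stereocentres untouched.

**Step 6**
Reactants: 9 silyl ether lactone
Product: 10 tert-butyl (2S,3R,4S)-2-[4-(benzyloxy)phenyl]-4-({[tert-butyl(dimethyl)silyl]oxy}methyl)-5-hydroxyoxolane-3-carboxylate (lactol, both epimers at the hemiacetal carbon C2)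
Conditions: i-Bu2AlH (1.1 equiv), CH2Cl2, −78 °C
Reagents that add atoms: none
Why: Partial reduction of a γ-lactone stops at the aluminium hemiacetal at −78 °C and is faster than attack on the hindered tert-butyl ester, and hydride is placed on C2 before the aryl group because the second nucleophile will enter anti to the C4 and C5 substituents and therefore has to be the aryl group.

**Step 7**
Reactants: 10 lactol
Product: 11 tert-butyl (2S,3R,4S)-5-(benzenesulfonyl)-2-[4-(benzyloxy)phenyl]-4-({[tert-butyl(dimethyl)silyl]oxy}methyl)oxolane-3-carboxylate (both epimers at C2)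
Conditions: PhSO2H, CaCl2, CH2Cl2, rt
Reagents that add atoms: benzenesulfinic acid, O=S(O)c1ccccc1
Why: Acid-promoted exchange of the lactol hydroxyl for sulfinate through the C2 oxocarbenium ion (formation of a 2-sulfonyl cyclic ether) is driven by uptake of water on CaCl2, is mild enough for the silyl ether, the tert-butyl ester and the benzylic C5–O bond, and gives C2 epimers that converge in the next step.

**Step 8**
Reactants: 11 sulfone; 12 1-(benzyloxy)-4-bromobenzene
Product: 15 tert-butyl (2S,3R,4S,5S)-2,5-bis[4-(benzyloxy)phenyl]-4-({[tert-butyl(dimethyl)silyl]oxy}methyl)oxolane-3-carboxylate, via arylmagnesium bromide 13 (not isolated), via arylzinc bromide 14 (not isolated)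
Conditions: 12, Mg, THF; ZnBr2, THF, 0 °C → rt; then 11, rt
Reagents that add atoms: none
Why: This is Lewis-acid-assisted substitution of a 2-sulfonyl cyclic ether by an organozinc reagent: the zinc and magnesium bromides ionise the C2–sulfonyl bond, and the oxocarbenium ion, in the envelope that keeps the C3 and C4 side chains pseudo-equatorial, should be attacked from inside the envelope on the face away from the C4 ester and C5 aryl group, so that the new aryl ends trans to the C5 aryl and cis to the C3 side chain (C2 = S), the 2,3-cis-3,4-trans-4,5-cis pattern known for arylzinc additions to 3,4-dialkyl-5-aryl-2-sulfonyloxolanes.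

**Step 9**
Reactants: 15 diaryl oxolane ester
Product: 16 {(2S,3S,4S,5S)-2,5-bis[4-(benzyloxy)phenyl]-4-({[tert-butyl(dimethyl)silyl]oxy}methyl)oxolan-3-yl}methanol
Conditions: LiAlH4, THF, 0 °C
Reagents that add atoms: none
Why: Ester reduction with LiAlH4 spares the silyl and benzyl ethers and all stereocentres and brings C4 to the oxidation level of C3.

**Step 10**
Reactants: 16 mono-silylated diol
Product: 17 [(2S,3S,4S,5S)-2,5-bis[4-(benzyloxy)phenyl]oxolane-3,4-diyl]dimethanol
Conditions: n-Bu4NF, THF, rt
Reagents that add atoms: none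
Why: Fluoride-induced desilylation gives the C2-symmetric diol, so that all later operations run in both directions at once.

**Step 11**
Reactants: 17 diol
Product: 18 (2S,3R,4R,5S)-2,5-bis[4-(benzyloxy)phenyl]oxolane-3,4-dicarbaldehyde (used crude)
Conditions: (COCl)2, DMSO, CH2Cl2, −78 °C; i-Pr2NEt, −78 → −30 °C
Reagents that add atoms: none
Why: In the Swern oxidation both alcohols become alkoxysulfonium ions before base is added, so no hydroxy aldehyde can close to a lactol and be over-oxidised, and the hindered base at low temperature should spare C3 and C4, where a single epimerisation would place three neighbouring substituents on one face.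

**Step 12**
Reactants: 19 4-bromoresorcinol
Product: 20 2,4-bis(benzyloxy)-1-bromobenzene
Conditions: BnBr (2.2 equiv), K2CO3, DMF, rt
Reagents that add atoms: benzyl bromide, BrCc1ccccc1
Why: Williamson ether synthesis takes place on both phenols.

**Step 13**
Reactants: 18 dialdehyde; 20 2,4-bis(benzyloxy)-1-bromobenzene
Product: 22 [(2S,3S,4S,5S)-2,5-bis[4-(benzyloxy)phenyl]oxolane-3,4-diyl]bis{[2,4-bis(benzyloxy)phenyl]methanol} (carbinol epimers), via aryllithium 21 (not isolated)
Conditions: 20 (3 equiv), n-BuLi, THF, −78 °C; then 18, −78 °C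
Reagents that add atoms: none
Why: Bromine–lithium exchange is followed by twofold 1,2-addition of the aryllithium to the aldehydes, which at −78 °C is faster than enolisation, and the uncontrolled carbinol centres are erased in the next step.

**Step 14**
Reactants: 22 bis-carbinol
Product: 23 [(2S,3R,4R,5S)-2,5-bis[4-(benzyloxy)phenyl]oxolane-3,4-diyl]bis{[2,4-bis(benzyloxy)phenyl]methanone}
Conditions: Dess–Martin periodinane (3 equiv), NaHCO3, CH2Cl2, 0 °C → rt
Reagents that add atoms: none
Why: Dess–Martin oxidation of both benzylic alcohols in a buffered, essentially neutral medium should neither ionise the electron-rich carbinols nor enolise the new ketones at C3 and C4.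

**Step 15**
Reactants: 23 hexabenzyl ether
Product: 24 [(2S,3R,4R,5S)-2,5-bis(4-hydroxyphenyl)oxolane-3,4-diyl]bis[(2,4-dihydroxyphenyl)methanone] (target, CNP0237262.3)
Conditions: H2 (1 atm), Pd/C, EtOAc/MeOH, rt, stopped after uptake for six benzyl groups
Reagents that add atoms: none
Why: Catalytic hydrogenolysis cleaves the six primary O-benzyl bonds much faster than the secondary, acyl-flanked benzylic C–O bonds of the ring or the deactivated aryl ketones, and the neutral medium avoids enolisation and retro-oxa-Michael opening.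

**Compound list**
1 | 2,2-dimethoxyacetaldehyde | COC(OC)C=O | starting material
2 | tert-butyl (triphenylphosphoranylidene)acetate | CC(C)(C)OC(=O)C=P(c1ccccc1)(c1ccccc1)c1ccccc1 | starting material
3 | tert-butyl (E)-4,4-dimethoxybut-2-enoate | COC(OC)/C=C/C(=O)OC(C)(C)C | intermediate
4 | tert-butyl (E)-4-oxobut-2-enoate | CC(C)(C)OC(=O)/C=C/C=O | intermediate
5 | 4-(benzyloxy)benzaldehyde | O=Cc1ccc(OCc2ccccc2)cc1 | starting material
6 | tert-butyl (2S,3R)-2-[4-(benzyloxy)phenyl]-5-oxooxolane-3-carboxylate | CC(C)(C)OC(=O)[C@@H]1CC(=O)O[C@@H]1c1ccc(OCc2ccccc2)cc1 | intermediate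
7 | lithium enolate of 6 (O–Li on C2, C2=C3) | [Li+].CC(C)(C)OC(=O)[C@@H]1C=C([O-])O[C@@H]1c1ccc(OCc2ccccc2)cc1 | intermediate (not isolated)
8 | tert-butyl (2S,3R,4S)-2-[4-(benzyloxy)phenyl]-4-(hydroxymethyl)-5-oxooxolane-3-carboxylate | CC(C)(C)OC(=O)[C@@H]1[C@@H](CO)C(=O)O[C@@H]1c1ccc(OCc2ccccc2)cc1 | intermediate
9 | tert-butyl (2S,3R,4S)-2-[4-(benzyloxy)phenyl]-4-({[tert-butyl(dimethyl)silyl]oxy}methyl)-5-oxooxolane-3-carboxylate | CC(C)(C)OC(=O)[C@@H]1[C@@H](CO[Si](C)(C)C(C)(C)C)C(=O)O[C@@H]1c1ccc(OCc2ccccc2)cc1 | intermediate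
10 | lactol of 9 (hemiacetal carbon unassigned) | CC(C)(C)OC(=O)[C@@H]1[C@@H](CO[Si](C)(C)C(C)(C)C)C(O)O[C@@H]1c1ccc(OCc2ccccc2)cc1 | intermediate
11 | 2-benzenesulfonyl ether from 10 (sulfonyl carbon unassigned) | CC(C)(C)OC(=O)[C@@H]1[C@@H](CO[Si](C)(C)C(C)(C)C)C(S(=O)(=O)c2ccccc2)O[C@@H]1c1ccc(OCc2ccccc2)cc1 | intermediate
12 | 1-(benzyloxy)-4-bromobenzene | Brc1ccc(OCc2ccccc2)cc1 | starting material
13 | [4-(benzyloxy)phenyl]magnesium bromide | Br[Mg]c1ccc(OCc2ccccc2)cc1 | intermediate (not isolated)
14 | [4-(benzyloxy)phenyl]zinc bromide | Br[Zn]c1ccc(OCc2ccccc2)cc1 | intermediate (not isolated)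
15 | tert-butyl (2S,3R,4S,5S)-2,5-bis[4-(benzyloxy)phenyl]-4-({[tert-butyl(dimethyl)silyl]oxy}methyl)oxolane-3-carboxylate | CC(C)(C)OC(=O)[C@@H]1[C@@H](CO[Si](C)(C)C(C)(C)C)[C@@H](c2ccc(OCc3ccccc3)cc2)O[C@@H]1c1ccc(OCc2ccccc2)cc1 | intermediate
16 | {(2S,3S,4S,5S)-2,5-bis[4-(benzyloxy)phenyl]-4-({[tert-butyl(dimethyl)silyl]oxy}methyl)oxolan-3-yl}methanol | OC[C@@H]1[C@@H](CO[Si](C)(C)C(C)(C)C)[C@@H](c2ccc(OCc3ccccc3)cc2)O[C@@H]1c1ccc(OCc2ccccc2)cc1 | intermediate
17 | [(2S,3S,4S,5S)-2,5-bis[4-(benzyloxy)phenyl]oxolane-3,4-diyl]dimethanol | OC[C@@H]1[C@@H](CO)[C@@H](c2ccc(OCc3ccccc3)cc2)O[C@@H]1c1ccc(OCc2ccccc2)cc1 | intermediate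
18 | (2S,3R,4R,5S)-2,5-bis[4-(benzyloxy)phenyl]oxolane-3,4-dicarbaldehyde | O=C[C@@H]1[C@@H](C=O)[C@@H](c2ccc(OCc3ccccc3)cc2)O[C@@H]1c1ccc(OCc2ccccc2)cc1 | intermediate
19 | 4-bromoresorcinol | Oc1ccc(Br)c(O)c1 | starting material
20 | 2,4-bis(benzyloxy)-1-bromobenzene | Brc1ccc(OCc2ccccc2)cc1OCc1ccccc1 | intermediate
21 | [2,4-bis(benzyloxy)phenyl]lithium | [Li]c1ccc(OCc2ccccc2)cc1OCc1ccccc1 | intermediate (not isolated)
22 | bis-carbinol (ring 2S,3S,4S,5S; carbinol carbons unassigned) | OC(c1ccc(OCc2ccccc2)cc1OCc1ccccc1)[C@@H]1[C@@H](C(O)c2ccc(OCc3ccccc3)cc2OCc2ccccc2)[C@@H](c2ccc(OCc3ccccc3)cc2)O[C@@H]1c1ccc(OCc2ccccc2)cc1 | intermediate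
23 | [(2S,3R,4R,5S)-2,5-bis[4-(benzyloxy)phenyl]oxolane-3,4-diyl]bis{[2,4-bis(benzyloxy)phenyl]methanone} | O=C(c1ccc(OCc2ccccc2)cc1OCc1ccccc1)[C@@H]1[C@@H](C(=O)c2ccc(OCc3ccccc3)cc2OCc2ccccc2)[C@@H](c2ccc(OCc3ccccc3)cc2)O[C@@H]1c1ccc(OCc2ccccc2)cc1 | intermediate
24 | [(2S,3R,4R,5S)-2,5-bis(4-hydroxyphenyl)oxolane-3,4-diyl]bis[(2,4-dihydroxyphenyl)methanone] | O=C(c1ccc(O)cc1O)[C@@H]1[C@@H](C(=O)c2ccc(O)cc2O)[C@@H](c2ccc(O)cc2)O[C@@H]1c1ccc(O)cc1 | target

**Total step count:** 15
**Longest linear sequence:** 14 (steps 1–11 and 13–15)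

**Steps most likely to fail**

**Step 3 (the labelled step).** The ester-stabilised homoenolate may be protonated at C4 faster than it adds to the electron-rich aldehyde, which leads to redox-ester or enolate chemistry. Enal 4 may also annulate with itself, and control of the face or of cis versus trans may be low.

The fallback is auxiliary-controlled aldol chemistry of known type, setting out from 5 and coming back at 6. (S)-4-Benzyl-1,3-oxazolidin-2-one is N-acylated (n-BuLi, methyl 4-chloro-4-oxobutanoate) to (S)-4-benzyl-3-(4-methoxy-4-oxobutanoyl)-1,3-oxazolidin-2-one F1. The magnesium-halide-catalysed anti-aldol reaction of this imide with 5 (MgCl2 cat., Et3N, Me3SiCl, EtOAc, rt) should give the O-trimethylsilyl anti-aldol adduct F2. The anti adduct is the one that maps onto the cis lactone, and the (S)-auxiliary is chosen on the chelated-enolate model. Catalytic acid in methanol removes the silyl group, and the free C5 hydroxyl closes onto the methyl ester to the cis lactone imide F3. LiOH/H2O2 (THF/H2O, 0 °C) removes the auxiliary to give (2S,3R)-2-[4-(benzyloxy)phenyl]-5-oxooxolane-3-carboxylic acid F4. Boc2O, DMAP (cat.) and t-BuOH convert this acid into 6.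

**Step 8.** Facial selectivity may be poor. The C3 side chain is mismatched with the C4/C5 bias, and a through-space interaction of the ester carbonyl with the cation may change the reactive envelope and send part of the aryl group to the wrong face.

The fallback is silicon-tethered intramolecular aryl delivery, setting out from 8 and coming back at 17. Grignard reagent 13 and Me2SiCl2 give chloro[4-(benzyloxy)phenyl]dimethylsilane F5, which silylates 8 (imidazole) to the aryldimethylsilyl ether lactone F6. i-Bu2AlH at −78 °C gives the lactol F7, and Ac2O/pyridine gives the anomeric acetate F8. BF3·OEt2 at low temperature ionises the acetate, and the oxocarbenium ion is attacked by the ipso carbon of the tethered, para-alkoxy-activated arylsilane through a six-membered transition state. This transition state can only reach the face that carries the C3 side chain, so the 2,3-cis relationship is enforced. Aqueous work-up frees tert-butyl (2S,3R,4S,5S)-2,5-bis[4-(benzyloxy)phenyl]-4-(hydroxymethyl)oxolane-3-carboxylate F9, and LiAlH4 reduces it to 17.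

**Step 4.** Proton transfer from C4–H to the enolate or to residual base may be followed by β-elimination of the C5 carboxylate (Stobbe-type ring opening) or by epimerisation of C4. Capture by gaseous formaldehyde may also be sluggish.

The fallback forms the C3–C bond at the aldehyde oxidation level by enamine catalysis, setting out from 6 and coming back at 10. i-Bu2AlH at −78 °C reduces 6 to the C3-unsubstituted lactol F10. Its open hydroxy-aldehyde form is α-hydroxymethylated with aqueous formaldehyde under diarylprolinol silyl ether catalysis in buffered toluene. Only the aldehyde α-carbon C3 can form the enamine, no strong base is present, and the catalyst antipode is matched to the substrate preference for C3 trans to C4. This gives the hydroxymethyl lactol F11. Selective silylation of its primary alcohol (TBSCl, imidazole, 0 °C) gives 10.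

**Further compounds**
F1 | step 3 | (S)-4-benzyl-3-(4-methoxy-4-oxobutanoyl)-1,3-oxazolidin-2-one | COC(=O)CCC(=O)N1[C@@H](Cc2ccccc2)COC1=O
F2 | step 3 | methyl (3R)-3-{(S)-[4-(benzyloxy)phenyl](trimethylsilyloxy)methyl}-4-[(4S)-4-benzyl-2-oxo-1,3-oxazolidin-3-yl]-4-oxobutanoate | COC(=O)C[C@H]([C@H](O[Si](C)(C)C)c1ccc(OCc2ccccc2)cc1)C(=O)N1[C@@H](Cc2ccccc2)COC1=O
F3 | step 3 | (4S)-4-benzyl-3-{(2S,3R)-2-[4-(benzyloxy)phenyl]-5-oxooxolane-3-carbonyl}-1,3-oxazolidin-2-one | O=C([C@@H]1CC(=O)O[C@@H]1c1ccc(OCc2ccccc2)cc1)N1[C@@H](Cc2ccccc2)COC1=O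
F4 | step 3 | (2S,3R)-2-[4-(benzyloxy)phenyl]-5-oxooxolane-3-carboxylic acid | OC(=O)[C@@H]1CC(=O)O[C@@H]1c1ccc(OCc2ccccc2)cc1
F5 | step 8 | chloro[4-(benzyloxy)phenyl]dimethylsilane | C[Si](C)(Cl)c1ccc(OCc2ccccc2)cc1
F6 | step 8 | tert-butyl (2S,3R,4S)-2-[4-(benzyloxy)phenyl]-4-[({[4-(benzyloxy)phenyl]dimethylsilyl}oxy)methyl]-5-oxooxolane-3-carboxylate | CC(C)(C)OC(=O)[C@@H]1[C@@H](CO[Si](C)(C)c2ccc(OCc3ccccc3)cc2)C(=O)O[C@@H]1c1ccc(OCc2ccccc2)cc1
F7 | step 8 | lactol of F6 (hemiacetal carbon unassigned) | CC(C)(C)OC(=O)[C@@H]1[C@@H](CO[Si](C)(C)c2ccc(OCc3ccccc3)cc2)C(O)O[C@@H]1c1ccc(OCc2ccccc2)cc1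
F8 | step 8 | anomeric acetate of F7 (acetal carbon unassigned) | CC(C)(C)OC(=O)[C@@H]1[C@@H](CO[Si](C)(C)c2ccc(OCc3ccccc3)cc2)C(OC(C)=O)O[C@@H]1c1ccc(OCc2ccccc2)cc1
F9 | step 8 | tert-butyl (2S,3R,4S,5S)-2,5-bis[4-(benzyloxy)phenyl]-4-(hydroxymethyl)oxolane-3-carboxylate | CC(C)(C)OC(=O)[C@@H]1[C@@H](CO)[C@@H](c2ccc(OCc3ccccc3)cc2)O[C@@H]1c1ccc(OCc2ccccc2)cc1
F10 | step 4 | tert-butyl (2S,3R)-2-[4-(benzyloxy)phenyl]-5-hydroxyoxolane-3-carboxylate (hemiacetal carbon unassigned) | CC(C)(C)OC(=O)[C@@H]1CC(O)O[C@@H]1c1ccc(OCc2ccccc2)cc1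
F11 | step 4 | tert-butyl (2S,3R,4S)-2-[4-(benzyloxy)phenyl]-5-hydroxy-4-(hydroxymethyl)oxolane-3-carboxylate (hemiacetal carbon unassigned) | CC(C)(C)OC(=O)[C@@H]1[C@@H](CO)C(O)O[C@@H]1c1ccc(OCc2ccccc2)cc1
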